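Everything rests on disconnecting the O1–C8a bond of the pyran ring. Because the C2 carbinol hangs from C4a through a cis C3=C4 double bond, its oxygen sits directly over C8a, the unsubstituted β-position of the C5 enone in the quinone ring. One operation therefore adds that hydroxyl 6-endo to C8a, closes the pyran ring and, with Ag2O in the flask, returns the cyclised hydroquinone to the 5,8-dione. The precursor is a 2-methoxy-6-(Z-alkenyl)-1,4-benzoquinone whose side chain already carries all three stereocentres; it is released from a bis-silylated hydroquinone by fluoride and Ag2O, so the ionisable tertiary allylic alcohol never meets acid.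

Key step: step 15

Assumption: in step 1 the (4R,5R)-diazaborolidine is taken to favour the chair that leads to (2R,3S)-3; the relative configuration does not depend on this, and the (4S,5S) reagent would be used instead if the sense proved opposite.

Step 1
Reactants: 1 geranyl propionate
Product: 3 (2R,3S)-3-ethenyl-2,3,7-trimethyloct-6-enoic acid, via boron ketene acetal 2 (not isolated)
Conditions: preformed (4R,5R)-2-bromo-1,3-bis[3,5-bis(trifluoromethyl)phenylsulfonyl]-4,5-diphenyl-1,3,2-diazaborolidine, iPr2NEt, CH2Cl2, −78 °C, then −20 to 4 °C; aqueous work-up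
Reagents that add atoms: none
Why: Enantioselective Ireland–Claisen rearrangement through a chiral boron ketene acetal: soft enolisation should place the methyl cis to O–B, the chair transition state with the (E)-allyl unit (homoprenyl equatorial) then fixes the 2,3-relative configuration, and the C2-symmetric diazaborolidine selects the chair that gives C2 (R) and the quaternary C3 (S).

Step 2
Reactants: 3 (2R,3S)-3-ethenyl-2,3,7-trimethyloct-6-enoic acid
Product: 4 (3R,4S)-4-ethenyl-3,4,8-trimethylnon-7-en-2-one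
Conditions: MeLi (2.5 equiv), Et2O, 0 °C to rt; poured into cold 1 M HCl
Reagents that add atoms: methyllithium, [Li]C
Why: Carboxylic acid to methyl ketone by double addition of MeLi: the lithium carboxylate takes up one MeLi to a gem-diolate that survives until the acidic quench, so no ketone is present while base is, and the α-stereocentre is preserved.

Step 3
Reactants: 4 (3R,4S)-4-ethenyl-3,4,8-trimethylnon-7-en-2-one
Product: 6 (4S,5R)-4-ethenyl-4,5-dimethyl-6-oxoheptanal, via epoxy ketone 5 (not isolated)
Conditions: m-CPBA, NaHCO3, CH2Cl2, 0 °C; then H5IO6, THF/H2O, 0 °C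
Reagents that add atoms: 3-chloroperoxybenzoic acid, OOC(=O)c1cccc(Cl)c1
Why: Prilezhaev epoxidation followed by periodic acid cleavage: the peracid picks the electron-rich trisubstituted alkene over the hindered vinyl group, and H5IO6 opens the oxirane and cleaves the resulting diol to the aldehyde with loss of acetone, both oxirane epimers giving the same product.

Step 4
Reactants: 6 (4S,5R)-4-ethenyl-4,5-dimethyl-6-oxoheptanal
Product: 7 (5S,6S)-5-ethenyl-1,5,6-trimethylcyclohex-1-ene
Conditions: TiCl3(DME)1.5, Zn–Cu, DME, reflux, slow addition of 6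
Reagents that add atoms: none
Why: Intramolecular McMurry coupling of a 1,6-keto aldehyde: low-valent titanium joins the two carbonyl carbons and deoxygenates the pinacolate to the trisubstituted ring alkene exactly where it is needed, an olefin-metathesis closure being avoided because the vinyl group would compete for a five-membered ring, and no stereocentre is involved.

Step 5
Reactants: 8 but-2-yn-1-ol
Product: 10 (2Z)-3-iodobut-2-en-1-ol, via cyclic alkenylaluminate 9 (not isolated)
Conditions: NaAlH2(OCH2CH2OMe)2, Et2O, 0 °C to rt; EtOAc; then I2, THF, −78 to 0 °C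
Reagents that add atoms: iodine, II
Why: Hydroxyl-directed trans-hydroalumination of a propargylic alcohol followed by iodinolysis: aluminium is delivered to C3 within a five-membered aluminate, so iodine replaces it with retention and ends cis to the CH2OH group.

Step 6
Reactants: 7 (5S,6S)-5-ethenyl-1,5,6-trimethylcyclohex-1-ene; 10 (2Z)-3-iodobut-2-en-1-ol
Product: 12 (2Z)-3-methyl-5-[(1S,2R)-1,2,3-trimethylcyclohex-3-en-1-yl]pent-2-en-1-ol, via B-alkyl-9-BBN 11 (not isolated)
Conditions: 9-BBN, THF, rt; then 10, Pd(dppf)Cl2, AsPh3, Cs2CO3, DMF/H2O, rt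
Reagents that add atoms: none
Why: Hydroboration followed by B-alkyl Suzuki–Miyaura coupling: 9-BBN adds at the terminal carbon of the vinyl group only, leaving the trisubstituted ring alkene, and the alkylborane couples with the vinyl iodide with retention of the Z geometry.

Step 7
Reactants: 12 (2Z)-3-methyl-5-[(1S,2R)-1,2,3-trimethylcyclohex-3-en-1-yl]pent-2-en-1-ol
Product: 13 [(2R,3S)-3-methyl-3-{2-[(1S,2R)-1,2,3-trimethylcyclohex-3-en-1-yl]ethyl}oxiran-2-yl]methanol
Conditions: Ti(OiPr)4, D-(−)-diisopropyl tartrate, t-BuOOH, 4 Å MS, CH2Cl2, −20 °C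
Reagents that add atoms: tert-butyl hydroperoxide, CC(C)(C)OO
Why: Sharpless asymmetric epoxidation: the titanium tartrate binds the allylic hydroxyl, ignores the ring alkene and, with the D-(−)-tartrate, should deliver oxygen to the face that gives the (2R,3S)-epoxide, which sets the future C2 of the chromene as S under reagent control.

Step 8
Reactants: 13 [(2R,3S)-3-methyl-3-{2-[(1S,2R)-1,2,3-trimethylcyclohex-3-en-1-yl]ethyl}oxiran-2-yl]methanol
Product: 14 (2S,3S)-3-(chloromethyl)-2-methyl-2-{2-[(1S,2R)-1,2,3-trimethylcyclohex-3-en-1-yl]ethyl}oxirane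
Conditions: PPh3, CCl4, NaHCO3, reflux
Reagents that add atoms: carbon tetrachloride, ClC(Cl)(Cl)Cl
Why: Appel chlorination of the primary alcohol under bicarbonate buffering, in which the trisubstituted oxirane is not opened and neither stereocentre is touched.

Step 9
Reactants: 14 (2S,3S)-3-(chloromethyl)-2-methyl-2-{2-[(1S,2R)-1,2,3-trimethylcyclohex-3-en-1-yl]ethyl}oxirane
Product: 15 (3S)-3-methyl-5-[(1S,2R)-1,2,3-trimethylcyclohex-3-en-1-yl]pent-1-yn-3-ol
Conditions: n-BuLi (3.5 equiv), THF, −40 °C; aqueous NH4Cl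
Reagents that add atoms: none
Why: Base-induced fragmentation of a 2,3-epoxy chloride to a propargylic alcohol: lithiation at CH2Cl, β-elimination that opens the oxirane and loss of HCl give the terminal alkyne, and because the tertiary C–O bond is never broken the S configuration is carried over.

Step 10
Reactants: 16 5-iodovanillin
Product: 18 2-iodo-6-methoxybenzene-1,4-diol, via aryl formate 17 (not isolated)
Conditions: H2O2 (30%), NaOH, H2O, 0 °C to rt, under N2; then HCl
Reagents that add atoms: hydrogen peroxide, OO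
Why: Dakin oxidation: hydroperoxide adds to the aldehyde para to the phenoxide, the electron-rich aryl group migrates to oxygen and the formate is saponified in the same flask.

Step 11
Reactants: 18 2-iodo-6-methoxybenzene-1,4-diol
Product: 19 1,4-bis(tert-butyldimethylsilyloxy)-2-iodo-6-methoxybenzene
Conditions: t-BuMe2SiCl, imidazole, DMF, rt to 40 °C
Reagents that add atoms: tert-butyldimethylsilyl chloride, CC(C)(C)[Si](C)(C)Cl
Why: Imidazole-promoted silyl ether formation on both phenols prevents benzofuran formation in the coupling and allows release with fluoride instead of acid or (NH4)2Ce(NO3)6.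

Step 12
Reactants: 15 (3S)-3-methyl-5-[(1S,2R)-1,2,3-trimethylcyclohex-3-en-1-yl]pent-1-yn-3-ol; 19 1,4-bis(tert-butyldimethylsilyloxy)-2-iodo-6-methoxybenzene
Product: 20 (3S)-1-[2,5-bis(tert-butyldimethylsilyloxy)-3-methoxyphenyl]-3-methyl-5-[(1S,2R)-1,2,3-trimethylcyclohex-3-en-1-yl]pent-1-yn-3-ol
Conditions: Pd(PPh3)2Cl2, CuI, Et3N, THF, 45 °C
Reagents that add atoms: none
Why: Sonogashira coupling of an aryl iodide with a terminal alkyne, to which the free tertiary alcohol, the aryl silyl ethers and the ring alkene are inert.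

Step 13
Reactants: 20 (3S)-1-[2,5-bis(tert-butyldimethylsilyloxy)-3-methoxyphenyl]-3-methyl-5-[(1S,2R)-1,2,3-trimethylcyclohex-3-en-1-yl]pent-1-yn-3-ol
Product: 21 (1Z,3S)-1-[2,5-bis(tert-butyldimethylsilyloxy)-3-methoxyphenyl]-3-methyl-5-[(1S,2R)-1,2,3-trimethylcyclohex-3-en-1-yl]pent-1-en-3-ol
Conditions: H2 (1 atm), Pd/CaCO3 poisoned with Pb(OAc)2 (Lindlar catalyst), quinoline, EtOAc, rt
Reagents that add atoms: none
Why: Lindlar semihydrogenation: syn delivery of hydrogen on the poisoned palladium surface gives the Z alkene and stops there, the hindered trisubstituted ring alkene not being reduced.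

Step 14
Reactants: 21 (1Z,3S)-1-[2,5-bis(tert-butyldimethylsilyloxy)-3-methoxyphenyl]-3-methyl-5-[(1S,2R)-1,2,3-trimethylcyclohex-3-en-1-yl]pent-1-en-3-ol
Product: 23 2-[(1Z,3S)-3-hydroxy-3-methyl-5-[(1S,2R)-1,2,3-trimethylcyclohex-3-en-1-yl]pent-1-en-1-yl]-6-methoxycyclohexa-2,5-diene-1,4-dione, via alkenyl hydroquinone 22 (not isolated)
Conditions: Bu4NF, AcOH, THF, 0 °C; work-up; then Ag2O, MgSO4, Et2O, 0 °C, dark, short contact
Reagents that add atoms: none
Why: Fluoride desilylation followed by Ag2O oxidation of the hydroquinone: both operations are non-acidic, so the tertiary allylic alcohol is not ionised, the Z alkene is kept and the quinone is reached without an acidic oxidant.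

Step 15
Reactants: 23 2-[(1Z,3S)-3-hydroxy-3-methyl-5-[(1S,2R)-1,2,3-trimethylcyclohex-3-en-1-yl]pent-1-en-1-yl]-6-methoxycyclohexa-2,5-diene-1,4-dione
Product: 25 (2S)-6-methoxy-2-methyl-2-{2-[(1S,2R)-1,2,3-trimethylcyclohex-3-en-1-yl]ethyl}-2H-chromene-5,8-dione, via chromene-5,8-diol 24 (not isolated)
Conditions: Ag2O (3 equiv), K2CO3 (cat.), 4 Å MS, toluene, 40 °C, dark
Reagents that add atoms: none
Why: The tertiary hydroxyl oxygen adds to C8a, giving an enolate of the C5 carbonyl that tautomerises to the aromatic chromene-5,8-diol 24, from which Ag2O removes two hydrogens to restore the quinone. The closest known reaction type is the intramolecular oxa-Michael addition of a tethered alcohol to a quinone with reoxidation in the same flask, as used for pyrano-fused quinones. The pyran ring (O1, C2, C3, C4, C4a, C8a) closes in the 6-endo-trig mode, the cis C3=C4 bond having already placed the oxygen over C8a. No stereocentre is created, and C2 keeps its S configuration because only its O–H bond reacts and no acid is present to ionise the allylic C–O bond. The step needs attack at C8a and not at C7 or at the C5 carbonyl: C7 is beyond the reach of the tether and lies on the methoxy-bearing (vinylogous ester) half of the ring, which is the less electrophilic one, while addition to the C5 carbonyl gives only a hemiketal that reverts.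

Compound list
1 | geranyl propionate [(2E)-3,7-dimethylocta-2,6-dien-1-yl propanoate] | CCC(=O)OC/C=C(\C)CCC=C(C)C | starting material
2 | boron ketene acetal of 1 (formed in the flask): enol oxygen bonded to B2 of (4R,5R)-1,3-bis[3,5-bis(trifluoromethyl)phenylsulfonyl]-4,5-diphenyl-1,3,2-diazaborolidine, methyl cis to O–B | C/C=C(\OB1N(S(=O)(=O)c2cc(cc(c2)C(F)(F)F)C(F)(F)F)[C@H](c2ccccc2)[C@@H](c2ccccc2)N1S(=O)(=O)c1cc(cc(c1)C(F)(F)F)C(F)(F)F)OC/C=C(\C)CCC=C(C)C | intermediate
3 | (2R,3S)-3-ethenyl-2,3,7-trimethyloct-6-enoic acid | C=C[C@](C)(CCC=C(C)C)[C@@H](C)C(=O)O | intermediate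
4 | (3R,4S)-4-ethenyl-3,4,8-trimethylnon-7-en-2-one | C=C[C@](C)(CCC=C(C)C)[C@@H](C)C(C)=O | intermediate
5 | (3R,4S)-4-[2-(3,3-dimethyloxiran-2-yl)ethyl]-3,4-dimethylhex-5-en-2-one (formed in the flask; both epimers at the oxirane CH) | C=C[C@](C)(CCC1OC1(C)C)[C@@H](C)C(C)=O | intermediate
6 | (4S,5R)-4-ethenyl-4,5-dimethyl-6-oxoheptanal | C=C[C@](C)(CCC=O)[C@@H](C)C(C)=O | intermediate
7 | (5S,6S)-5-ethenyl-1,5,6-trimethylcyclohex-1-ene (6-methyl cis to ethenyl) | C=C[C@]1(C)CCC=C(C)[C@@H]1C | intermediate
8 | but-2-yn-1-ol | CC#CCO | starting material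
9 | sodium 2,2-bis(2-methoxyethoxy)-3-methyl-2,5-dihydro-1,2-oxaaluminol-2-uide (cyclic alkenylaluminate, formed in the flask) | CC1=CCO[Al-]1(OCCOC)OCCOC.[Na+] | intermediate
10 | (2Z)-3-iodobut-2-en-1-ol | C/C(I)=C/CO | intermediate
11 | 9-{2-[(1R,2R)-1,2,3-trimethylcyclohex-3-en-1-yl]ethyl}-9-borabicyclo[3.3.1]nonane (formed in the flask; ring arranged in space as in 7, the C1 descriptor changes only because boron lowers the priority of the chain) | C(C[C@]1(C)CCC=C(C)[C@@H]1C)B1C2CCCC1CCC2 | intermediate
12 | (2Z)-3-methyl-5-[(1S,2R)-1,2,3-trimethylcyclohex-3-en-1-yl]pent-2-en-1-ol | OC/C=C(/C)CC[C@]1(C)CCC=C(C)[C@@H]1C | intermediate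
13 | [(2R,3S)-3-methyl-3-{2-[(1S,2R)-1,2,3-trimethylcyclohex-3-en-1-yl]ethyl}oxiran-2-yl]methanol | OC[C@H]1O[C@@]1(C)CC[C@]2(C)CCC=C(C)[C@@H]2C | intermediate
14 | (2S,3S)-3-(chloromethyl)-2-methyl-2-{2-[(1S,2R)-1,2,3-trimethylcyclohex-3-en-1-yl]ethyl}oxirane | ClC[C@H]1O[C@@]1(C)CC[C@]2(C)CCC=C(C)[C@@H]2C | intermediate
15 | (3S)-3-methyl-5-[(1S,2R)-1,2,3-trimethylcyclohex-3-en-1-yl]pent-1-yn-3-ol | C#C[C@](C)(CC[C@]1(C)CCC=C(C)[C@@H]1C)O | intermediate
16 | 5-iodovanillin (4-hydroxy-3-iodo-5-methoxybenzaldehyde) | COc1cc(C=O)cc(I)c1O | starting material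
17 | 4-hydroxy-3-iodo-5-methoxyphenyl formate (formed in the flask) | COc1cc(OC=O)cc(I)c1O | intermediate
18 | 2-iodo-6-methoxybenzene-1,4-diol | COc1cc(O)cc(I)c1O | intermediate
19 | 1,4-bis(tert-butyldimethylsilyloxy)-2-iodo-6-methoxybenzene | COc1cc(O[Si](C)(C)C(C)(C)C)cc(I)c1O[Si](C)(C)C(C)(C)C | intermediate
20 | (3S)-1-[2,5-bis(tert-butyldimethylsilyloxy)-3-methoxyphenyl]-3-methyl-5-[(1S,2R)-1,2,3-trimethylcyclohex-3-en-1-yl]pent-1-yn-3-ol | COc1cc(O[Si](C)(C)C(C)(C)C)cc(C#C[C@](C)(CC[C@]2(C)CCC=C(C)[C@@H]2C)O)c1O[Si](C)(C)C(C)(C)C | intermediate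
21 | (1Z,3S)-1-[2,5-bis(tert-butyldimethylsilyloxy)-3-methoxyphenyl]-3-methyl-5-[(1S,2R)-1,2,3-trimethylcyclohex-3-en-1-yl]pent-1-en-3-ol | COc1cc(O[Si](C)(C)C(C)(C)C)cc(/C=C\[C@](C)(CC[C@]2(C)CCC=C(C)[C@@H]2C)O)c1O[Si](C)(C)C(C)(C)C | intermediate
22 | 2-[(1Z,3S)-3-hydroxy-3-methyl-5-[(1S,2R)-1,2,3-trimethylcyclohex-3-en-1-yl]pent-1-en-1-yl]-6-methoxybenzene-1,4-diol (formed in the flask) | COc1cc(O)cc(/C=C\[C@](C)(CC[C@]2(C)CCC=C(C)[C@@H]2C)O)c1O | intermediate
23 | 2-[(1Z,3S)-3-hydroxy-3-methyl-5-[(1S,2R)-1,2,3-trimethylcyclohex-3-en-1-yl]pent-1-en-1-yl]-6-methoxycyclohexa-2,5-diene-1,4-dione (precursor of the key step) | COC1=CC(=O)C=C(/C=C\[C@](C)(CC[C@]2(C)CCC=C(C)[C@@H]2C)O)C1=O | intermediate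
24 | (2S)-6-methoxy-2-methyl-2-{2-[(1S,2R)-1,2,3-trimethylcyclohex-3-en-1-yl]ethyl}-2H-chromene-5,8-diol (formed in the flask) | COc1cc(O)c2c(c1O)C=C[C@](C)(CC[C@]1(C)CCC=C(C)[C@@H]1C)O2 | intermediate
25 | (2S)-6-methoxy-2-methyl-2-{2-[(1S,2R)-1,2,3-trimethylcyclohex-3-en-1-yl]ethyl}-2H-chromene-5,8-dione | COC1=CC(=O)C2=C(C=C[C@](C)(CC[C@]3(C)CCC=C(C)[C@@H]3C)O2)C1=O | target

Total step count: 15.
Longest linear sequence: 12 steps (steps 1–4, 6–9 and 12–15, from geranyl propionate).

Steps most likely to fail

Step 15. The hindered tertiary hydroxyl may add to C8a too slowly, so that Z to E isomerisation of the side-chain alkene or redox decomposition of the quinone overtakes ring closure. The fallback sets out from 15 and comes back to the route at 25. It forms the same O1–C8a bond by addition–elimination instead of oxidative conjugate addition. Commercial 1,2,4,5-tetramethoxybenzene is lithiated with n-BuLi and iodinated to 3-iodo-1,2,4,5-tetramethoxybenzene F1. Sonogashira coupling with 15 should give the aryl alkyne F2, and Lindlar semihydrogenation the Z alkene F3. Brief oxidative demethylation with (NH4)2Ce(NO3)6 in cold aqueous MeCN should give the 2,5-dimethoxyquinone F4. In F4 the carbon that becomes C8a already carries a methoxy leaving group. With a trace of K2CO3 in MeCN the tertiary hydroxyl should displace that methoxy group (a vinylogous transesterification) and give 25 with loss of methanol and no change of oxidation level. The ceric step is acidic and is the weak point of this fallback.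

Step 1. Soft enolisation at boron may be incomplete or unselective, and the rearrangement to the quaternary carbon is slow, which would erode both diastereo- and enantiocontrol. The fallback sets out from 1 and comes back at 3. Enolisation with LiN(iPr)2 in THF/DMPU at −78 °C and trapping with Me3SiCl should give the silyl ketene acetal F5 with methyl cis to O–Si. On warming it rearranges through the same chair, and aqueous work-up should give the racemic acid F6 with the required relative configuration. The acid is resolved by crystallisation with 1-phenylethylamine, the enantiomer of the amine being chosen so that the salt F7 of the (2R,3S)-acid is the less soluble one. Acidification of F7 returns 3.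

Step 4. Deoxygenation of the titanium-bound pinacolate may stall, the centre next to the ketone may epimerise on the Lewis-acidic metal, and the volatile hydrocarbon may be lost on isolation. The fallback sets out from 6 and comes back at 7. Pinacol cyclisation with SmI2 in THF/t-BuOH at −78 °C should give the cis-diol F8. Thiocarbonyldiimidazole in hot toluene converts it to the cyclic thiocarbonate F9. Heating F9 in P(OMe)3 (Corey–Winter olefination) extrudes CO2 and sulfur to give 7 under non-acidic conditions.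

Further compounds
F1 | step 15 | 3-iodo-1,2,4,5-tetramethoxybenzene | COc1cc(OC)c(OC)c(I)c1OC
F2 | step 15 | (3S)-3-methyl-1-(2,3,5,6-tetramethoxyphenyl)-5-[(1S,2R)-1,2,3-trimethylcyclohex-3-en-1-yl]pent-1-yn-3-ol | COc1cc(OC)c(OC)c(C#C[C@](C)(CC[C@]2(C)CCC=C(C)[C@@H]2C)O)c1OC
F3 | step 15 | (1Z,3S)-3-methyl-1-(2,3,5,6-tetramethoxyphenyl)-5-[(1S,2R)-1,2,3-trimethylcyclohex-3-en-1-yl]pent-1-en-3-ol | COc1cc(OC)c(OC)c(/C=C\[C@](C)(CC[C@]2(C)CCC=C(C)[C@@H]2C)O)c1OC
F4 | step 15 | 3-[(1Z,3S)-3-hydroxy-3-methyl-5-[(1S,2R)-1,2,3-trimethylcyclohex-3-en-1-yl]pent-1-en-1-yl]-2,5-dimethoxycyclohexa-2,5-diene-1,4-dione | COC1=CC(=O)C(OC)=C(/C=C\[C@](C)(CC[C@]2(C)CCC=C(C)[C@@H]2C)O)C1=O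
F5 | step 1 | {[(1Z)-1-{[(2E)-3,7-dimethylocta-2,6-dien-1-yl]oxy}prop-1-en-1-yl]oxy}trimethylsilane | C/C=C(\O[Si](C)(C)C)OC/C=C(\C)CCC=C(C)C
F6 | step 1 | racemic (2R*,3S*)-3-ethenyl-2,3,7-trimethyloct-6-enoic acid (racemate of 3; one enantiomer drawn) | C=C[C@](C)(CCC=C(C)C)[C@@H](C)C(=O)O
F7 | step 1 | 1-phenylethylammonium (2R,3S)-3-ethenyl-2,3,7-trimethyloct-6-enoate (one enantiomer of the amine, its stereochemistry not shown) | C=C[C@](C)(CCC=C(C)C)[C@@H](C)C(=O)[O-].CC([NH3+])c1ccccc1
F8 | step 4 | 4-ethenyl-2,3,4-trimethylcyclohexane-1,2-diol, cis-diol with C3 and C4 as in 6 (configuration at C1 and C2 not assigned) | C=C[C@]1(C)CCC(O)C(C)(O)[C@@H]1C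
F9 | step 4 | 5-ethenyl-3a,4,5-trimethylhexahydro-1,3-benzodioxole-2-thione, cis-fused with C4 and C5 as in 6 | C=C[C@]1(C)CCC2OC(=S)OC2(C)[C@@H]1C
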